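Amounts first: each flask is charged with 0.027 M of substrate, and I want the part of it that stands as target at 10 min.

    target ⇌ isomer of the product A (k1 = 9.64 × 10⁻⁴ s⁻¹, Ea1 = 106 kJ mol⁻¹)
    substrate ⇌ isomer of the product A (K2 = 49, k2 = 0.00492 s⁻¹, Ea2 = 111 kJ mol⁻¹, ΔH2 = 22.0 kJ mol⁻¹)
    substrate ⇌ target (K3 = 0.39, k3 = 0.0167 s⁻¹, Ea3 = 100 kJ mol⁻¹, ΔH3 = −4.00 kJ mol⁻¹)
    target ⇌ isomer of the product B (K4 = 0.653, k4 = 0.00151 s⁻¹, Ea4 = 102 kJ mol⁻¹, ΔH4 = −25.0 kJ mol⁻¹)
    (constants at 100 °C)

| flask | substrate | time | remark | temperature |
|---|---|---|---|---|
| grey | 0.027 M | 10 min | at 75 °C until 2.0 min, from then on at 100 °C |  |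
| red | 0.027 M | 10 min |  | 100 °C |
| ochre | 0.027 M | 10 min |  | 75 °C |

* which flask leads in amount of target, in percent of the substrate charged ("all alike" within 1.5 percentage points) (grey / red / ochre / all alike)
* how much target is there at the end, in percent of the substrate charged: grey
* how much target is there at the end, in percent of the substrate charged: red
* how much target is there at the end, in percent of the substrate charged: ochre

- the list of constants is for 100 °C, to be carried to other temperatures by the activation energies and enthalpies

The balance constant K of substrate and target is 0.39 at 100 °C and 0.428 at 75 °C. In ochre, substrate and target relax with a half-life of 2.10 min, shorter than the 29.6 min of substrate and isomer of the product A. So I treat the two as a pool in pre-equilibrium, where target holds the share s = K/(1+K): 30.0 % in ochre and 28.1 % at 100 °C.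

For ochre the bound from above is this share, since the pool starts as the whole charge and shrinks: 30.0 %. At 75 °C the exits are 0.0226 min⁻¹ from substrate to isomer of the product A, 0.00497 min⁻¹ from target to that isomer, and 0.00855 min⁻¹ from target to isomer of the product B. Letting the whole pool leave by their sum gives a rough bound from below: 20.9 %.

To tighten this, I weight each exit to isomer of the product A by its share and leave the reversible step to isomer of the product B out. This gives the drain constant D = (1−s)k₂ + s·k₁, the pool's pseudo-first-order loss: 0.0173 min⁻¹ in ochre and 0.229 min⁻¹ at 100 °C. In logarithms the pool loses L = Dt/ln(10) decades, and target is s lowered by L powers of 10. Ochre loses 0.0753 decades, so I commit to 25.2 %. Red loses 0.993, giving 2.85 %. Grey spends 2.0 min cold and the rest hot, so it loses 0.809, giving 4.35 %. My leader is ochre.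

The forecast names ochre, with 4.7 % (4 % to 5.5 %) for grey, 3.5 % (3 % to 4.1 %) for red and 24 % (22 % to 26 %) for ochre, which “has lost little to the isomers”. Its ochre value lies inside my bracket, while its red value stands above mine, and so does its grey value.

The simulation gives 4.75 % for grey, 3.48 % for red and 23.9 % for ochre, so ochre leads.

The neighbour is ochre read at 40 min instead of 10 min. The temperature is held, so D stays and the pool loses 0.301 decades. That predicts target at 15.0 % and substrate at 35.0 %. Ochre at that reading holds 14.2 % target and 32.1 % substrate.

All constants are invented; the rest is arithmetic.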